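Ring B is built, not bought. In the salicylic acid ring, C1 (CO2H) lies between the oxygenated carbons C2 (OH) and C6 (O-aryl), so C1 is read as a malonate carbon, C2 as an ester carbonyl and C6 as an aryl enol ether carbon. Disconnecting C2–C3 unfolds ring B into dienylidene malonate 16, in which the C3–C5 chain already carries the prenyl unit and C6 the ring A aryloxy group. One base-induced vinylogous Dieckmann closure forms C2–C3, closes ring B and aromatises it to salicylate 18 with every substituent in place. Desilylation, acetylation and a double deallylation then give the target.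

Key step: step 10

Assumption: 5-methylhex-4-enal (12) is taken as purchasable; ring A is drawn from 2-methoxy-4-methylphenol, whose substitution pattern fixes which catechol oxygen becomes the diaryl ether oxygen, and the target has no stereocentre.

Abbreviations: TBS = tert-butyldimethylsilyl; ArO = 2-(allyloxy)-6-{[(tert-butyldimethylsilyl)oxy]methyl}-4-methylphenoxy; ring B atoms are numbered C1 (carboxyl-bearing), C2 (OH), C3 (prenyl), C4, C5, C6 (O-aryl).

Step 1
Reactants: 1 2-methoxy-4-methylphenol
Product: 2 2-hydroxy-3-methoxy-5-methylbenzaldehyde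
Conditions: MgCl2, Et3N, (CH2O)n, MeCN, reflux; then 1 M HCl
Reagents that add atoms: paraformaldehyde (formaldehyde), C=O
Why: Magnesium-phenoxide-directed ortho-formylation (Casnati–Skattebøl) can only occur at C6, because the para position carries the methyl group and the other ortho position the methoxy group, and a second equivalent of formaldehyde oxidises the benzylic alkoxide by hydride transfer.

Step 2
Reactants: 2 2-hydroxy-3-methoxy-5-methylbenzaldehyde
Product: 3 2,3-dihydroxy-5-methylbenzaldehyde
Conditions: BBr3, CH2Cl2, −78 °C to rt; then H2O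
Reagents that add atoms: none
Why: Lewis-acid cleavage of the aryl methyl ether by BBr3, assisted by the neighbouring chelating phenol, should leave the aldehyde intact after aqueous work-up.

Step 3
Reactants: 3 2,3-dihydroxy-5-methylbenzaldehyde
Product: 4 3-(allyloxy)-2-hydroxy-5-methylbenzaldehyde
Conditions: NaH (2.1 equiv), DMSO, rt; allyl bromide (1.0 equiv), rt; then aq. NH4Cl
Reagents that add atoms: allyl bromide, C=CCBr
Why: Williamson etherification of the dianion, in which the 2-oxide is delocalised into the formyl group, so the more basic, non-conjugated 3-oxide should take the single equivalent of allyl bromide.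

Step 4
Reactants: 4 3-(allyloxy)-2-hydroxy-5-methylbenzaldehyde
Product: 5 2-(allyloxy)-6-(hydroxymethyl)-4-methylphenol
Conditions: NaBH4, MeOH/THF, 0 °C
Reagents that add atoms: none
Why: Borohydride reduction of the salicylaldehyde to the benzylic alcohol, with the allyl ether and the arene inert.

Step 5
Reactants: 5 2-(allyloxy)-6-(hydroxymethyl)-4-methylphenol
Product: 6 2-(allyloxy)-6-{[(tert-butyldimethylsilyl)oxy]methyl}-4-methylphenol
Conditions: TBSCl (1.05 equiv), imidazole, CH2Cl2, 0 °C
Reagents that add atoms: tert-butyldimethylsilyl chloride, CC(C)(C)[Si](C)(C)Cl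
Why: Silylation of the primary benzylic hydroxyl is much faster than that of the hydrogen-bonded, doubly ortho-substituted phenol, so one equivalent of silyl chloride should give the mono-ether with the phenol free.

Step 6
Reactants: 7 diallyl malonate; 8 acetyl chloride
Product: 9 diallyl 2-acetylmalonate
Conditions: MgCl2, Et3N, MeCN, 0 °C to rt; then 1 M HCl
Reagents that add atoms: none
Why: Rathke C-acylation of the chelated magnesium enolate of the malonate by the acid chloride under soft enolisation.

Step 7
Reactants: 9 diallyl 2-acetylmalonate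
Product: 10 diallyl 2-(1-chloroethylidene)malonate
Conditions: POCl3, Bu3N, toluene, 90 °C
Reagents that add atoms: phosphoryl chloride, O=P(Cl)(Cl)Cl
Why: The enol of the tricarbonyl compound is phosphorylated and chloride displaces the phosphate by addition–elimination, the standard route to β-chloroalkylidene malonates, and the two identical esters leave no alkene geometry to control.

Step 8
Reactants: 6 2-(allyloxy)-6-{[(tert-butyldimethylsilyl)oxy]methyl}-4-methylphenol; 10 diallyl 2-(1-chloroethylidene)malonate
Product: 11 diallyl 2-[1-(ArO)ethylidene]malonate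
Conditions: NaH, DMF, 0 °C; then 10, 0 °C to rt
Reagents that add atoms: none
Why: Nucleophilic vinylic substitution by addition–elimination, in which the phenoxide adds to the β-carbon of the alkylidene malonate (a vinylogous acid chloride) and chloride leaves, so the diaryl ether oxygen is installed before ring B exists.

Step 9
Reactants: 11 diallyl 2-[1-(ArO)ethylidene]malonate; 12 5-methylhex-4-enal
Product: 16 diallyl 2-[(2E)-1-(ArO)-7-methylocta-2,6-dien-1-ylidene]malonate, via lithium aldolate 13 (not isolated), via dihydropyranone 14 (not isolated), via lithium trienoate 15 (not isolated)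
Conditions: LiN(iPr)2 (1.1 equiv), THF, −78 °C; 12 (1.2 equiv), −78 °C to rt; then allyl bromide, Bu4NI (cat.), DMF, rt
Reagents that add atoms: allyl bromide, C=CCBr
Why: Vinylogous Stobbe-type condensation, in which the γ-lithiated dienolate of 11 adds through its CH2 terminus to the aldehyde, the aldolate lactonises onto the cis ester (the thermodynamic trap known from kavalactone syntheses), the released lithium allyloxide triggers E1cB opening of the dihydropyranone to the (4E)-dienyl half-ester carboxylate, and O-alkylation with allyl bromide restores the symmetrical diallyl ester.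

Step 10
Reactants: 16 diallyl 2-[(2E)-1-(ArO)-7-methylocta-2,6-dien-1-ylidene]malonate
Product: 18 allyl 6-(ArO)-2-hydroxy-3-(3-methylbut-2-en-1-yl)benzoate, via cyclohexadienone 17 (not isolated)
Conditions: KOtBu (1.5 equiv), THF/t-BuOH, 0 °C to 40 °C; then aq. NH4Cl
Reagents that add atoms: none
Why: Proposed new method: tert-butoxide removes a C3 hydrogen, acidified vinylogously through C4=C5 and C6=C1 by both esters, to give a trienolate whose C3 terminus attacks the ester carbonyl C2 lying cis to the chain; the tetrahedral intermediate expels allyloxide to give dienone 17, and alkoxide removes the remaining C3 hydrogen so that the ring aromatises to the chelated salicylate phenoxide. The closest known reaction types are Claisen and Dieckmann aromatisations of poly-β-carbonyl chains to salicylates and the closure of dienylketenes or dienylidene malonates to phenols; the bond formation can equally be read as a 6π-electrocyclisation of the 1-allyloxy-1-oxidotriene C2=C1–C6=C5–C4=C3. Ring B closes in the 6-(enolendo)-exo-trig mode by formation of C2–C3, and no stereocentre results because the C3 centre of 17 is lost on enolisation. The closure needs C4 cis to C1 across the enolate C5=C6 bond, a geometry that arises only on deprotonation of the s-cis C5–C6 rotamer; the alcohol cosolvent keeps proton transfer reversible, so both anion geometries interconvert and drain through the irreversible aromatisation, whatever the E geometry of C4=C5 in 16. Regiochemistry is unambiguous because the two esters are identical and C3 is the only carbon acid that can reach them. Cyclisation through oxygen and re-addition of alkoxide are reversible, and the bulky, poorly nucleophilic base is chosen so that exchange of the C6 aryloxy group by addition–elimination, isomerisation of the allyl ether and sigmatropic shift of the allyl ester enolate do not compete at this temperature.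

Step 11
Reactants: 18 allyl 6-(ArO)-2-hydroxy-3-(3-methylbut-2-en-1-yl)benzoate
Product: 19 allyl 6-[2-(allyloxy)-6-(hydroxymethyl)-4-methylphenoxy]-2-hydroxy-3-(3-methylbut-2-en-1-yl)benzoate
Conditions: Bu4NF, AcOH, THF, 0 °C to rt
Reagents that add atoms: none
Why: Fluoride-induced desilylation of the primary silyl ether, with acetic acid buffering keeping the liberated alkoxide protonated so that the allyl ester is not attacked and no eight-membered lactone forms.

Step 12
Reactants: 19 allyl 6-[2-(allyloxy)-6-(hydroxymethyl)-4-methylphenoxy]-2-hydroxy-3-(3-methylbut-2-en-1-yl)benzoate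
Product: 20 allyl 6-[2-(acetoxymethyl)-6-(allyloxy)-4-methylphenoxy]-2-hydroxy-3-(3-methylbut-2-en-1-yl)benzoate
Conditions: Ac2O (1.1 equiv), pyridine, CH2Cl2, 0 °C
Reagents that add atoms: acetic anhydride, CC(=O)OC(C)=O
Why: Acylation of the unhindered primary benzylic alcohol is far faster than that of the salicylate hydroxyl, which is hydrogen-bonded to the ester carbonyl and flanked by the prenyl group, so one equivalent of anhydride should give the mono-acetate.

Step 13
Reactants: 20 allyl 6-[2-(acetoxymethyl)-6-(allyloxy)-4-methylphenoxy]-2-hydroxy-3-(3-methylbut-2-en-1-yl)benzoate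
Product: 21 6-[2-(acetoxymethyl)-6-hydroxy-4-methylphenoxy]-2-hydroxy-3-(3-methylbut-2-en-1-yl)benzoic acid (7-O-acetylsecopenicillide C)
Conditions: Pd(PPh3)4 (5 mol %), morpholine, THF, rt; then dilute citric acid
Reagents that add atoms: none
Why: Tsuji–Trost deallylation, in which zerovalent palladium ionises both the allyl ester and the allyl aryl ether to π-allyl complexes that morpholine captures, freeing the carboxylic acid and the ring A phenol while the acetate, the prenyl alkene and the diaryl ether are untouched.

Compound list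
1 | 2-methoxy-4-methylphenol | COc1cc(C)ccc1O | starting material
2 | 2-hydroxy-3-methoxy-5-methylbenzaldehyde | COc1cc(C)cc(C=O)c1O | intermediate
3 | 2,3-dihydroxy-5-methylbenzaldehyde | Cc1cc(O)c(O)c(C=O)c1 | intermediate
4 | 3-(allyloxy)-2-hydroxy-5-methylbenzaldehyde | C=CCOc1cc(C)cc(C=O)c1O | intermediate
5 | 2-(allyloxy)-6-(hydroxymethyl)-4-methylphenol | C=CCOc1cc(C)cc(CO)c1O | intermediate
6 | 2-(allyloxy)-6-{[(tert-butyldimethylsilyl)oxy]methyl}-4-methylphenol | C=CCOc1cc(C)cc(CO[Si](C)(C)C(C)(C)C)c1O | intermediate
7 | diallyl malonate | C=CCOC(=O)CC(=O)OCC=C | starting material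
8 | acetyl chloride | CC(=O)Cl | starting material
9 | diallyl 2-acetylmalonate | CC(=O)C(C(=O)OCC=C)C(=O)OCC=C | intermediate
10 | diallyl 2-(1-chloroethylidene)malonate | CC(Cl)=C(C(=O)OCC=C)C(=O)OCC=C | intermediate
11 | diallyl 2-[1-(2-(allyloxy)-6-{[(tert-butyldimethylsilyl)oxy]methyl}-4-methylphenoxy)ethylidene]malonate | CC(Oc1c(CO[Si](C)(C)C(C)(C)C)cc(C)cc1OCC=C)=C(C(=O)OCC=C)C(=O)OCC=C | intermediate
12 | 5-methylhex-4-enal | CC(C)=CCCC=O | starting material
13 | lithium alkoxide of diallyl 2-[1-(2-(allyloxy)-6-{[(tert-butyldimethylsilyl)oxy]methyl}-4-methylphenoxy)-3-hydroxy-7-methyloct-6-en-1-ylidene]malonate, racemic | [Li+].[O-]C(CCC=C(C)C)CC(Oc1c(CO[Si](C)(C)C(C)(C)C)cc(C)cc1OCC=C)=C(C(=O)OCC=C)C(=O)OCC=C | intermediate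
14 | allyl 4-(2-(allyloxy)-6-{[(tert-butyldimethylsilyl)oxy]methyl}-4-methylphenoxy)-6-(4-methylpent-3-en-1-yl)-2-oxo-5,6-dihydro-2H-pyran-3-carboxylate, racemic | C=CCOC(=O)C1=C(Oc2c(CO[Si](C)(C)C(C)(C)C)cc(C)cc2OCC=C)CC(CCC=C(C)C)OC1=O | intermediate
15 | lithium (2Z,4E)-2-[(allyloxy)carbonyl]-3-(2-(allyloxy)-6-{[(tert-butyldimethylsilyl)oxy]methyl}-4-methylphenoxy)-9-methyldeca-2,4,8-trienoate | [Li+].[O-]C(=O)/C(C(=O)OCC=C)=C(/Oc1c(CO[Si](C)(C)C(C)(C)C)cc(C)cc1OCC=C)\C=C\CCC=C(C)C | intermediate
16 | diallyl 2-[(2E)-1-(2-(allyloxy)-6-{[(tert-butyldimethylsilyl)oxy]methyl}-4-methylphenoxy)-7-methylocta-2,6-dien-1-ylidene]malonate | C=CCOC(=O)C(C(=O)OCC=C)=C(Oc1c(CO[Si](C)(C)C(C)(C)C)cc(C)cc1OCC=C)/C=C/CCC=C(C)C | intermediate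
17 | allyl 2-(2-(allyloxy)-6-{[(tert-butyldimethylsilyl)oxy]methyl}-4-methylphenoxy)-5-(3-methylbut-2-en-1-yl)-6-oxocyclohexa-1,3-diene-1-carboxylate, racemic | C=CCOC(=O)C1=C(Oc2c(CO[Si](C)(C)C(C)(C)C)cc(C)cc2OCC=C)C=CC(CC=C(C)C)C1=O | intermediate
18 | allyl 6-(2-(allyloxy)-6-{[(tert-butyldimethylsilyl)oxy]methyl}-4-methylphenoxy)-2-hydroxy-3-(3-methylbut-2-en-1-yl)benzoate | C=CCOC(=O)c1c(O)c(CC=C(C)C)ccc1Oc1c(CO[Si](C)(C)C(C)(C)C)cc(C)cc1OCC=C | intermediate
19 | allyl 6-[2-(allyloxy)-6-(hydroxymethyl)-4-methylphenoxy]-2-hydroxy-3-(3-methylbut-2-en-1-yl)benzoate | C=CCOC(=O)c1c(O)c(CC=C(C)C)ccc1Oc1c(CO)cc(C)cc1OCC=C | intermediate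
20 | allyl 6-[2-(acetoxymethyl)-6-(allyloxy)-4-methylphenoxy]-2-hydroxy-3-(3-methylbut-2-en-1-yl)benzoate | C=CCOC(=O)c1c(O)c(CC=C(C)C)ccc1Oc1c(COC(C)=O)cc(C)cc1OCC=C | intermediate
21 | 6-[2-(acetoxymethyl)-6-hydroxy-4-methylphenoxy]-2-hydroxy-3-(3-methylbut-2-en-1-yl)benzoic acid (7-O-acetylsecopenicillide C) | CC(=O)OCc1cc(C)cc(O)c1Oc1ccc(CC=C(C)C)c(O)c1C(=O)O | target

Total step count: 13. Longest linear sequence: 11 steps (steps 1–5 and 8–13); steps 6 and 7 form the two-step malonate branch.

Steps most likely to fail

Step 10 (key step). The trienolate may persist without closing, because the ester carbonyl is deactivated within the delocalised anion or the anion stays in the unproductive C5=C6 geometry. Alkoxide may also exchange the C6 aryloxy group by addition–elimination. The fallback makes the diaryl ether by arene coupling, sets out from 6 and comes back at 18. 2-Bromo-6-hydroxybenzoic acid would be condensed with acetone ((CF3CO)2O, CF3CO2H) to 5-bromo-2,2-dimethyl-4H-1,3-benzodioxin-4-one F1. Copper-catalysed Ullmann etherification of F1 with 6 (CuI, picolinic acid, K3PO4, DMSO, 90 °C) should give 5-(ArO)-2,2-dimethyl-4H-1,3-benzodioxin-4-one F2. Sodium allyloxide in THF at 0 °C would open the dioxinone to allyl 2-(ArO)-6-hydroxybenzoate F3. Ortho C-prenylation of the sodium phenoxide of F3 (NaH, toluene, 1-bromo-3-methylbut-2-ene) at C3 should then give 18.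

Step 9. Proton transfer from the enolisable aldehyde to the stabilised dienolate, attack through the α-carbon followed by retro-aldol, or incomplete eliminative opening before alkylation could erode the one-pot sequence. The fallback builds the whole chain before the aryl ether is installed, sets out from 12, 7 and 6 and comes back at 16. Doebner condensation of 12 with malonic acid (pyridine, piperidine, 80 °C) would give (2E)-7-methylocta-2,6-dienoic acid F4, and oxalyl chloride with catalytic DMF its chloride, (2E)-7-methylocta-2,6-dienoyl chloride F5. C-Acylation of 7 with F5 (MgCl2, Et3N, MeCN) should give diallyl 2-[(2E)-7-methylocta-2,6-dienoyl]malonate F6. POCl3/Bu3N would convert F6 into diallyl 2-[(2E)-1-chloro-7-methylocta-2,6-dien-1-ylidene]malonate F7. Addition–elimination of the sodium phenoxide of 6 (NaH, DMF, 0 °C) on F7 should give 16.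

Step 8. Addition of the doubly ortho-substituted phenoxide to the tetrasubstituted chloroalkene carbon may be slow, so that dehydrochlorination of 10 to an allenyl malonate and its oligomerisation take over. The fallback forms the aryl enol ether on an alkyne and adds the second ester afterwards, sets out from 6 and comes back at 11. Base-mediated conjugate addition of 6 to allyl but-2-ynoate (K2CO3, DMF, 60 °C) should give allyl (2E)-3-(ArO)but-2-enoate F8. Deprotonation of F8 (LiN(iPr)2, 2 equiv, THF, −78 °C) and C-acylation of the dienolate at the α-carbon with allyl chloroformate would give the lithium dienolate of 11, which on protonation (with a trace of Et3N to return the double bond into conjugation) gives 11.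

Further compounds
F1 | step 10 | 5-bromo-2,2-dimethyl-4H-1,3-benzodioxin-4-one | CC1(C)OC(=O)c2c(Br)cccc2O1
F2 | step 10 | 5-(2-(allyloxy)-6-{[(tert-butyldimethylsilyl)oxy]methyl}-4-methylphenoxy)-2,2-dimethyl-4H-1,3-benzodioxin-4-one | CC1(C)OC(=O)c2c(Oc3c(CO[Si](C)(C)C(C)(C)C)cc(C)cc3OCC=C)cccc2O1
F3 | step 10 | allyl 2-(2-(allyloxy)-6-{[(tert-butyldimethylsilyl)oxy]methyl}-4-methylphenoxy)-6-hydroxybenzoate | C=CCOC(=O)c1c(O)cccc1Oc1c(CO[Si](C)(C)C(C)(C)C)cc(C)cc1OCC=C
F4 | step 9 | (2E)-7-methylocta-2,6-dienoic acid | CC(C)=CCC/C=C/C(=O)O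
F5 | step 9 | (2E)-7-methylocta-2,6-dienoyl chloride | CC(C)=CCC/C=C/C(=O)Cl
F6 | step 9 | diallyl 2-[(2E)-7-methylocta-2,6-dienoyl]malonate | CC(C)=CCC/C=C/C(=O)C(C(=O)OCC=C)C(=O)OCC=C
F7 | step 9 | diallyl 2-[(2E)-1-chloro-7-methylocta-2,6-dien-1-ylidene]malonate | CC(C)=CCC/C=C/C(Cl)=C(C(=O)OCC=C)C(=O)OCC=C
F8 | step 8 | allyl (2E)-3-(2-(allyloxy)-6-{[(tert-butyldimethylsilyl)oxy]methyl}-4-methylphenoxy)but-2-enoate | C=CCOC(=O)/C=C(\C)Oc1c(CO[Si](C)(C)C(C)(C)C)cc(C)cc1OCC=C
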